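**Assumption:** the stereodescriptors are read from the SMILES as drawn (lactone 4S,5R; C10 R; C16 R; C18 R; oxolane C19 R, C20 R, C22 R; 6E,8Z,12E,14E), and the chain is numbered C1 (lactone C=O) to C24 (CH2OH).

## Retrosynthetic overview

1. C7–C8: Stille coupling of lactone stannane 34 (fragment 4) with vinyl iodide 28, then desilylation.
2. C15–C16, the C16 stereocentre and the C14=C15 alkene: one-flask methylalumination of enyne 7 (fragment 1), alanate addition to the lactate-derived α-mesyloxy ketone 24 (fragment 3), and a stereospecific 1,2-alkenyl shift (semipinacol).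
3. C18–C19: chelated titanium enolate of lactate ketone 19 plus the oxocarbenium ion released from bicyclic acetal 15 (fragment 2).
4. Fragments 1 and 2 both come from alkyne 2 (C10 and C20 methyl stereocentres); C22 is set by Sharpless epoxidation and hydride opening.
5. Ring order: the oxolane ring closes first (inside bicyclic acetal 15, step 9; unmasked in step 12); the dihydropyranone ring closes by ring-closing metathesis on fragment 4 (step 20) and is attached last.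

## Route

**Fragment 1 (C8–C15)**

Step 1
Reactants: 1 (2S)-3-bromo-2-methylpropan-1-ol
Product: 2 (2R)-2-methylpent-4-yn-1-ol
Conditions: LiC≡CH·H2NCH2CH2NH2 (3 equiv), DMSO, 0 °C → rt
Reagents that add atoms: lithium acetylide–ethylenediamine complex, [Li+].[C-]#C.NCCN
Why: SN2 alkynylation of the primary bromide (excess acetylide carries the hydroxyl as its alkoxide); the stereocentre is untouched and only its descriptor changes.

Step 2
Reactants: 2 (2R)-2-methylpent-4-yn-1-ol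
Product: 4 (2R,4E)-5-iodo-2-methylpent-4-en-1-ol, via alkenylzirconocene chloride 3 (not isolated)
Conditions: Cp2Zr(H)Cl (2.2 equiv), THF, rt; then I2, 0 °C
Reagents that add atoms: iodine, II
Why: syn-hydrozirconation puts zirconium on the terminal carbon and iodinolysis proceeds with retention, giving the E-vinyl iodide.

Step 3
Reactants: 4 (2R,4E)-5-iodo-2-methylpent-4-en-1-ol
Product: 5 (2R,4E)-2-methylhept-4-en-6-yn-1-ol
Conditions: HC≡CMgBr, ZnBr2, THF; Pd(PPh3)4 (5 mol %), rt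
Reagents that add atoms: ethynylmagnesium bromide, C#C[Mg]Br
Why: Negishi alkynylation with ethynylzinc bromide gives the terminal E-enyne directly with retention of alkene geometry.

Step 4
Reactants: 5 (2R,4E)-2-methylhept-4-en-6-yn-1-ol
Product: 6 (2R,4E)-2-methylhept-4-en-6-ynal
Conditions: Dess–Martin periodinane, CH2Cl2, 0 °C → rt
Reagents that add atoms: none
Why: Dess–Martin oxidation is non-basic, so the α-methyl stereocentre is kept; the aldehyde is used crude.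

Step 5
Reactants: 6 (2R,4E)-2-methylhept-4-en-6-ynal
Product: 7 (3Z,5R,7E)-3-iodo-5-methyldeca-3,7-dien-9-yne
Conditions: [Ph3PCH2CH2CH3]Br, n-BuLi, THF, 0 °C; I2, −78 °C; NaN(SiMe3)2, −78 → −20 °C; then 6, −78 °C → rt
Reagents that add atoms: (1-iodopropylidene)triphenylphosphorane (made in the flask), CCC(I)=P(c1ccccc1)(c1ccccc1)c1ccccc1
Why: Stork–Zhao-type Wittig olefination with the α-iodo ylide gives the Z-iodoalkene (iodine cis to the chain), which fixes the later 8Z geometry.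

**Fragment 2 (C19–C24)**

Step 6
Reactants: 2 (2R)-2-methylpent-4-yn-1-ol
Product: 9 (4R)-5,5-dimethoxy-4-methylpent-1-yne, via (2R)-2-methylpent-4-ynal 8 (not isolated)
Conditions: TEMPO (10 mol %), PhI(OAc)2, CH2Cl2, rt; then HC(OMe)3, MeOH, PPTS (cat.), rt
Reagents that add atoms: trimethyl orthoformate, COC(OC)OC
Why: nitroxyl-catalysed oxidation and acetalisation in one flask avoid isolating the volatile, epimerisable aldehyde.

Step 7
Reactants: 9 (4R)-5,5-dimethoxy-4-methylpent-1-yne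
Product: 12 (2E,5R)-6,6-dimethoxy-3,5-dimethylhex-2-en-1-ol, via alkenyl(dimethyl)alane 10 (not isolated), via lithium alkenylaluminate 11 (not isolated)
Conditions: AlMe3 (2.5 equiv), Cp2ZrCl2 (20 mol %), CH2Cl2, 0 °C; volatiles removed; n-BuLi, THF, −78 °C; (CH2O)n, −78 °C → rt
Reagents that add atoms: trimethylaluminium, C[Al](C)C; formaldehyde (as paraformaldehyde), C=O
Why: Negishi zirconium-catalysed syn-methylalumination (methyl to the internal carbon) and alanate hydroxymethylation give the E-trisubstituted allylic alcohol.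

Step 8
Reactants: 12 (2E,5R)-6,6-dimethoxy-3,5-dimethylhex-2-en-1-ol
Product: 13 {(2R,3R)-3-[(2R)-3,3-dimethoxy-2-methylpropyl]-3-methyloxiran-2-yl}methanol
Conditions: Ti(Oi-Pr)4 (10 mol %), D-(−)-diethyl tartrate (12 mol %), t-BuOOH, 4 Å MS, CH2Cl2, −20 °C
Reagents that add atoms: tert-butyl hydroperoxide, CC(C)(C)OO
Why: Sharpless asymmetric epoxidation; D-(−)-tartrate gives the (2R,3R)-epoxide of an E-3-methyl-2-alkenol (as for geraniol) and so sets the C22 C–O stereocentre.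

Step 9
Reactants: 13 {(2R,3R)-3-[(2R)-3,3-dimethoxy-2-methylpropyl]-3-methyloxiran-2-yl}methanol
Product: 15 (1S,5R,7R)-5,7-dimethyl-2,8-dioxabicyclo[3.2.1]octane, via diol 14 (not isolated)
Conditions: NaAlH2(OCH2CH2OMe)2, THF, 0 °C; aqueous potassium sodium tartrate work-up; then PPTS (cat.), 4 Å MS, CH2Cl2, rt
Reagents that add atoms: none
Why: hydroxyl-directed hydride opening at the carbon next to CH2OH leaves the tertiary C22–O bond intact (1,3-diol), and acid-catalysed transacetalisation then closes the oxolane ring inside a self-protected bicyclic acetal.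

**Fragment 3 (C16–C24)**

Step 10
Reactants: 16 methyl (2R)-2-hydroxypropanoate
Product: 17 methyl (2R)-2-(benzyloxy)propanoate
Conditions: BnOC(=NH)CCl3, TfOH (cat.), cyclohexane/CH2Cl2, rt
Reagents that add atoms: benzyl 2,2,2-trichloroacetimidate, ClC(Cl)(Cl)C(=N)OCc1ccccc1
Why: acid-catalysed imidate benzylation is non-basic, so the lactate centre does not racemise.

Step 11
Reactants: 17 methyl (2R)-2-(benzyloxy)propanoate
Product: 19 (2R)-2-(benzyloxy)pentan-3-one, via Weinreb amide 18 (not isolated)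
Conditions: MeNH(OMe)·HCl, i-PrMgCl, THF, −20 °C; then EtMgBr, 0 °C; aq. NH4Cl
Reagents that add atoms: ethylmagnesium bromide, CC[Mg]Br
Why: Weinreb amide formation and Grignard addition in one flask; the chelated tetrahedral intermediate stops at the ketone.

Step 12
Reactants: 19 (2R)-2-(benzyloxy)pentan-3-one; 15 (1S,5R,7R)-5,7-dimethyl-2,8-dioxabicyclo[3.2.1]octane
Product: 21 (2R,4R)-2-(benzyloxy)-4-[(2R,3R,5R)-5-(2-hydroxyethyl)-3,5-dimethyloxolan-2-yl]pentan-3-one, via trichlorotitanium enolate 20 (not isolated)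
Conditions: TiCl4 (1.1 equiv), i-Pr2NEt (1.1 equiv), CH2Cl2, −78 °C; then 15, TiCl4 (1.0 equiv), −78 → −40 °C
Reagents that add atoms: none
Why: the chelated Z-titanium enolate of an α-benzyloxy ketone (Urpí-type) adds through an open transition state to the oxolanyl oxocarbenium ion formed when TiCl4 cleaves the less hindered C19–O24 bond; the enolate reacts on the face anti to the lactate methyl of the chelate (sets C18, R), and the cation reacts on the exo face anti to the leaving oxygen and the C20 methyl (sets C19, R, 2,3-trans).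

Step 13
Reactants: 21 (2R,4R)-2-(benzyloxy)-4-[(2R,3R,5R)-5-(2-hydroxyethyl)-3,5-dimethyloxolan-2-yl]pentan-3-one
Product: 22 (2R,4R)-2-hydroxy-4-[(2R,3R,5R)-5-(2-hydroxyethyl)-3,5-dimethyloxolan-2-yl]pentan-3-one
Conditions: H2 (1 atm), Pd/C, EtOAc, rt
Reagents that add atoms: none
Why: neutral hydrogenolysis of the benzyl ether, done before any alkene is present.

Step 14
Reactants: 22 (2R,4R)-2-hydroxy-4-[(2R,3R,5R)-5-(2-hydroxyethyl)-3,5-dimethyloxolan-2-yl]pentan-3-one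
Product: 24 (2R,4R)-4-[(2R,3R,5R)-5-{2-[(tert-butyldimethylsilyl)oxy]ethyl}-3,5-dimethyloxolan-2-yl]-3-oxopentan-2-yl methanesulfonate, via silyl ether 23 (not isolated)
Conditions: TBSCl (1.05 equiv), imidazole, CH2Cl2, −20 °C; then Et3N, MsCl, 0 °C
Reagents that add atoms: tert-butyldimethylsilyl chloride, CC(C)(C)[Si](C)(C)Cl; methanesulfonyl chloride, CS(=O)(=O)Cl
Why: the primary alcohol is silylated much faster than the hindered α-ketol, which is then mesylated in the same flask with retention at C16.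

**Key union**

Step 15
Reactants: 7 (3Z,5R,7E)-3-iodo-5-methyldeca-3,7-dien-9-yne; 24 (2R,4R)-4-[(2R,3R,5R)-5-{2-[(tert-butyldimethylsilyl)oxy]ethyl}-3,5-dimethyloxolan-2-yl]-3-oxopentan-2-yl methanesulfonate
Product: 28 (3Z,5R,7E,9E,11R,13R)-13-[(2R,3R,5R)-5-{2-[(tert-butyldimethylsilyl)oxy]ethyl}-3,5-dimethyloxolan-2-yl]-3-iodo-5,9,11-trimethyltetradeca-3,7,9-trien-12-one, via dienyl(dimethyl)alane 25 (not isolated), via lithium dienyl(trimethyl)aluminate 26 (not isolated), via mesyloxy aluminium alkoxide 27 (not isolated)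
Conditions: 7, AlMe3 (2 equiv), Cp2ZrCl2 (25 mol %), CH2Cl2, 0 °C → rt; volatiles removed; MeLi (1.0 equiv), THF/toluene, −78 °C; 24, −78 °C; then Me2AlCl (2 equiv), −78 → −20 °C
Reagents that add atoms: trimethylaluminium, C[Al](C)C
Why: Proposed new method: a one-flask carboaluminative semipinacol union in which aluminium first carries the nucleophile and then acts as the Lewis acid. Syn-methylalumination of the enyne sets the 14E alkene; the alanate transfers its dienyl group to the C17 ketone (no free alkyllithium ever meets the C8 iodide); Me2AlCl then turns the aluminate into a Lewis-acidic alkoxyalane that activates the mesylate, and the dienyl group, antiperiplanar to the C16–O bond, shifts 1,2 with inversion at C16 (16R) while C17 becomes the ketone, so both C17 epimers converge. The closest known reactions are the two-step Suzuki–Tsuchihashi sequence (alkenyl-metal addition to an α-mesyloxy ketone, then Et3Al-promoted stereospecific 1,2-alkenyl shift) and Negishi alkenylalanate additions to carbonyl compounds.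

**Fragment 4 (C1–C7)**

Step 16
Reactants: 29 prop-2-yn-1-ol
Product: 30 (2E)-3-(tributylstannyl)prop-2-en-1-ol
Conditions: Bu3SnH, AIBN (cat.), neat, 80 °C
Reagents that add atoms: tributyltin hydride, CCCC[SnH](CCCC)CCCC
Why: radical hydrostannation under equilibrating conditions favours the E-β-stannyl isomer, which is separated by chromatography.

Step 17
Reactants: 30 (2E)-3-(tributylstannyl)prop-2-en-1-ol
Product: 31 (2E)-3-(tributylstannyl)prop-2-enal
Conditions: MnO2, CH2Cl2, rt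
Reagents that add atoms: none
Why: chemoselective allylic oxidation that leaves the C–Sn bond alone.

Step 18
Reactants: 31 (2E)-3-(tributylstannyl)prop-2-enal
Product: 32 (1E,3S,4S)-4-methyl-1-(tributylstannyl)hexa-1,5-dien-3-ol
Conditions: trans-2-butene, n-BuLi, KOt-Bu, THF, −78 → −45 °C; (−)-Ipc2BOMe, −78 °C; BF3·OEt2; 31, −78 °C; then NaOH, H2O2, 0 °C
Reagents that add atoms: (E)-but-2-ene, C/C=C/C, delivered as (E)-crotylbis(isopinocampheyl)borane, C/C=C/CB([C@@H]1C[C@@H]2C[C@H]([C@H]1C)C2(C)C)[C@@H]1C[C@@H]2C[C@H]([C@H]1C)C2(C)C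
Why: Brown crotylboration through a chair transition state; the E-crotyl group gives the anti relationship (C4/C5) and the (−)-Ipc ligands direct attack to the Si face of the aldehyde (sets C5).

Step 19
Reactants: 32 (1E,3S,4S)-4-methyl-1-(tributylstannyl)hexa-1,5-dien-3-ol
Product: 33 (1E,3S,4S)-4-methyl-1-(tributylstannyl)hexa-1,5-dien-3-yl prop-2-enoate
Conditions: CH2=CHCOCl, Et3N, DMAP (cat.), CH2Cl2, 0 °C
Reagents that add atoms: acryloyl chloride, C=CC(=O)Cl
Why: simple O-acylation; no stereocentre is involved.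

Step 20
Reactants: 33 (1E,3S,4S)-4-methyl-1-(tributylstannyl)hexa-1,5-dien-3-yl prop-2-enoate
Product: 34 (5S,6S)-5-methyl-6-[(E)-2-(tributylstannyl)ethenyl]-5,6-dihydro-2H-pyran-2-one
Conditions: second-generation Grubbs catalyst RuCl2(=CHPh)(H2IMes)(PCy3) (5 mol %), CH2Cl2 (5 mM), 40 °C
Reagents that add atoms: none
Why: ring-closing metathesis starts at the terminal vinyl group and closes onto the acrylate to give the six-membered lactone; the bulky internal vinylstannane is a spectator.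

**Endgame**

Step 21
Reactants: 28 (3Z,5R,7E,9E,11R,13R)-13-[(2R,3R,5R)-5-{2-[(tert-butyldimethylsilyl)oxy]ethyl}-3,5-dimethyloxolan-2-yl]-3-iodo-5,9,11-trimethyltetradeca-3,7,9-trien-12-one; 34 (5S,6S)-5-methyl-6-[(E)-2-(tributylstannyl)ethenyl]-5,6-dihydro-2H-pyran-2-one
Product: 35 (5S,6R)-6-[(1E,3Z,5R,7E,9E,11R,13R)-13-[(2R,3R,5R)-5-{2-[(tert-butyldimethylsilyl)oxy]ethyl}-3,5-dimethyloxolan-2-yl]-3-ethyl-5,9,11-trimethyl-12-oxotetradeca-1,3,7,9-tetraen-1-yl]-5-methyl-5,6-dihydro-2H-pyran-2-one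
Conditions: Pd2(dba)3 (5 mol %), AsPh3 (40 mol %), NMP, rt
Reagents that add atoms: none
Why: Stille coupling under base-free Farina conditions retains both alkene geometries (6E,8Z) and spares the epimerisable C16 centre and the lactone.

Step 22
Reactants: 35 (5S,6R)-6-[(1E,3Z,5R,7E,9E,11R,13R)-13-[(2R,3R,5R)-5-{2-[(tert-butyldimethylsilyl)oxy]ethyl}-3,5-dimethyloxolan-2-yl]-3-ethyl-5,9,11-trimethyl-12-oxotetradeca-1,3,7,9-tetraen-1-yl]-5-methyl-5,6-dihydro-2H-pyran-2-one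
Product: 36 (5S,6R)-6-[(1E,3Z,5R,7E,9E,11R,13R)-3-ethyl-13-[(2R,3R,5R)-5-(2-hydroxyethyl)-3,5-dimethyloxolan-2-yl]-5,9,11-trimethyl-12-oxotetradeca-1,3,7,9-tetraen-1-yl]-5-methyl-5,6-dihydro-2H-pyran-2-one
Conditions: HF·pyridine, pyridine, THF, 0 °C
Reagents that add atoms: none
Why: buffered fluoride desilylation of the primary silyl ether; non-basic, so the lactone and the β,γ-unsaturated ketone survive.

## Compound list

1 | (2S)-3-bromo-2-methylpropan-1-ol | OC[C@H](C)CBr | starting material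
2 | (2R)-2-methylpent-4-yn-1-ol | OC[C@H](C)CC#C | intermediate
3 | chlorobis(cyclopentadienyl)[(1E,4R)-5-hydroxy-4-methylpent-1-en-1-yl]zirconium (hydroxyl carried as its zirconium alkoxide) | OC[C@H](C)C/C=C/[Zr](Cl)(C1C=CC=C1)C1C=CC=C1 | intermediate (not isolated)
4 | (2R,4E)-5-iodo-2-methylpent-4-en-1-ol | OC[C@H](C)C/C=C/I | intermediate
5 | (2R,4E)-2-methylhept-4-en-6-yn-1-ol | OC[C@H](C)C/C=C/C#C | intermediate
6 | (2R,4E)-2-methylhept-4-en-6-ynal | O=C[C@H](C)C/C=C/C#C | intermediate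
7 | (3Z,5R,7E)-3-iodo-5-methyldeca-3,7-dien-9-yne (fragment 1) | CC/C(I)=C/[C@H](C)C/C=C/C#C | intermediate
8 | (2R)-2-methylpent-4-ynal | O=C[C@H](C)CC#C | intermediate (not isolated)
9 | (4R)-5,5-dimethoxy-4-methylpent-1-yne | COC(OC)[C@H](C)CC#C | intermediate
10 | [(1E,4R)-5,5-dimethoxy-2,4-dimethylpent-1-en-1-yl]dimethylalumane | COC(OC)[C@H](C)C/C(C)=C/[Al](C)C | intermediate (not isolated)
11 | lithium butyl[(1E,4R)-5,5-dimethoxy-2,4-dimethylpent-1-en-1-yl]dimethylaluminate | [Li+].COC(OC)[C@H](C)C/C(C)=C/[Al-](C)(C)CCCC | intermediate (not isolated)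
12 | (2E,5R)-6,6-dimethoxy-3,5-dimethylhex-2-en-1-ol | COC(OC)[C@H](C)C/C(C)=C/CO | intermediate
13 | {(2R,3R)-3-[(2R)-3,3-dimethoxy-2-methylpropyl]-3-methyloxiran-2-yl}methanol | COC(OC)[C@H](C)C[C@@]1(C)O[C@@H]1CO | intermediate
14 | (3R,5R)-6,6-dimethoxy-3,5-dimethylhexane-1,3-diol | COC(OC)[C@H](C)C[C@@](C)(O)CCO | intermediate (not isolated)
15 | (1S,5R,7R)-5,7-dimethyl-2,8-dioxabicyclo[3.2.1]octane (fragment 2) | C[C@@H]1C[C@]2(C)CCO[C@H]1O2 | intermediate
16 | methyl (2R)-2-hydroxypropanoate | C[C@@H](O)C(=O)OC | starting material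
17 | methyl (2R)-2-(benzyloxy)propanoate | C[C@@H](OCc1ccccc1)C(=O)OC | intermediate
18 | (2R)-2-(benzyloxy)-N-methoxy-N-methylpropanamide | C[C@@H](OCc1ccccc1)C(=O)N(C)OC | intermediate (not isolated)
19 | (2R)-2-(benzyloxy)pentan-3-one | C[C@@H](OCc1ccccc1)C(=O)CC | intermediate
20 | trichloro{[(2Z,4R)-4-(benzyloxy)pent-2-en-3-yl]oxy}titanium | C/C=C(\O[Ti](Cl)(Cl)Cl)[C@@H](C)OCc1ccccc1 | intermediate (not isolated)
21 | (2R,4R)-2-(benzyloxy)-4-[(2R,3R,5R)-5-(2-hydroxyethyl)-3,5-dimethyloxolan-2-yl]pentan-3-one | C[C@@H](OCc1ccccc1)C(=O)[C@H](C)[C@@H]1O[C@@](C)(CCO)C[C@H]1C | intermediate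
22 | (2R,4R)-2-hydroxy-4-[(2R,3R,5R)-5-(2-hydroxyethyl)-3,5-dimethyloxolan-2-yl]pentan-3-one | C[C@@H](O)C(=O)[C@H](C)[C@@H]1O[C@@](C)(CCO)C[C@H]1C | intermediate
23 | (2R,4R)-4-[(2R,3R,5R)-5-{2-[(tert-butyldimethylsilyl)oxy]ethyl}-3,5-dimethyloxolan-2-yl]-2-hydroxypentan-3-one | C[C@@H](O)C(=O)[C@H](C)[C@@H]1O[C@@](C)(CCO[Si](C)(C)C(C)(C)C)C[C@H]1C | intermediate (not isolated)
24 | (2R,4R)-4-[(2R,3R,5R)-5-{2-[(tert-butyldimethylsilyl)oxy]ethyl}-3,5-dimethyloxolan-2-yl]-3-oxopentan-2-yl methanesulfonate (fragment 3) | C[C@@H](OS(C)(=O)=O)C(=O)[C@H](C)[C@@H]1O[C@@](C)(CCO[Si](C)(C)C(C)(C)C)C[C@H]1C | intermediate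
25 | [(1E,3E,6R,7Z)-8-iodo-2,6-dimethyldeca-1,3,7-trien-1-yl]dimethylalumane | CC/C(I)=C/[C@H](C)C/C=C/C(C)=C/[Al](C)C | intermediate (not isolated)
26 | lithium [(1E,3E,6R,7Z)-8-iodo-2,6-dimethyldeca-1,3,7-trien-1-yl]trimethylaluminate | [Li+].CC/C(I)=C/[C@H](C)C/C=C/C(C)=C/[Al-](C)(C)C | intermediate (not isolated)
27 | (2R,3RS,4E,6E,9R,10Z)-3-[(1R)-1-[(2R,3R,5R)-5-{2-[(tert-butyldimethylsilyl)oxy]ethyl}-3,5-dimethyloxolan-2-yl]ethyl]-3-[(dimethylalumanyl)oxy]-11-iodo-5,9-dimethyltrideca-4,6,10-trien-2-yl methanesulfonate | CC/C(I)=C/[C@H](C)C/C=C/C(C)=C/C(O[Al](C)C)([C@@H](C)OS(C)(=O)=O)[C@H](C)[C@@H]1O[C@@](C)(CCO[Si](C)(C)C(C)(C)C)C[C@H]1C | intermediate (not isolated)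
28 | (3Z,5R,7E,9E,11R,13R)-13-[(2R,3R,5R)-5-{2-[(tert-butyldimethylsilyl)oxy]ethyl}-3,5-dimethyloxolan-2-yl]-3-iodo-5,9,11-trimethyltetradeca-3,7,9-trien-12-one | CC/C(I)=C/[C@H](C)C/C=C/C(C)=C/[C@@H](C)C(=O)[C@H](C)[C@@H]1O[C@@](C)(CCO[Si](C)(C)C(C)(C)C)C[C@H]1C | intermediate
29 | prop-2-yn-1-ol | OCC#C | starting material
30 | (2E)-3-(tributylstannyl)prop-2-en-1-ol | CCCC[Sn](CCCC)(CCCC)/C=C/CO | intermediate
31 | (2E)-3-(tributylstannyl)prop-2-enal | CCCC[Sn](CCCC)(CCCC)/C=C/C=O | intermediate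
32 | (1E,3S,4S)-4-methyl-1-(tributylstannyl)hexa-1,5-dien-3-ol | CCCC[Sn](CCCC)(CCCC)/C=C/[C@@H](O)[C@@H](C)C=C | intermediate
33 | (1E,3S,4S)-4-methyl-1-(tributylstannyl)hexa-1,5-dien-3-yl prop-2-enoate | CCCC[Sn](CCCC)(CCCC)/C=C/[C@@H](OC(=O)C=C)[C@@H](C)C=C | intermediate
34 | (5S,6S)-5-methyl-6-[(E)-2-(tributylstannyl)ethenyl]-5,6-dihydro-2H-pyran-2-one (fragment 4) | CCCC[Sn](CCCC)(CCCC)/C=C/[C@H]1OC(=O)C=C[C@@H]1C | intermediate
35 | (5S,6R)-6-[(1E,3Z,5R,7E,9E,11R,13R)-13-[(2R,3R,5R)-5-{2-[(tert-butyldimethylsilyl)oxy]ethyl}-3,5-dimethyloxolan-2-yl]-3-ethyl-5,9,11-trimethyl-12-oxotetradeca-1,3,7,9-tetraen-1-yl]-5-methyl-5,6-dihydro-2H-pyran-2-one | CCC(=C/[C@H](C)C/C=C/C(C)=C/[C@@H](C)C(=O)[C@H](C)[C@@H]1O[C@@](C)(CCO[Si](C)(C)C(C)(C)C)C[C@H]1C)/C=C/[C@H]1OC(=O)C=C[C@@H]1C | intermediate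
36 | (5S,6R)-6-[(1E,3Z,5R,7E,9E,11R,13R)-3-ethyl-13-[(2R,3R,5R)-5-(2-hydroxyethyl)-3,5-dimethyloxolan-2-yl]-5,9,11-trimethyl-12-oxotetradeca-1,3,7,9-tetraen-1-yl]-5-methyl-5,6-dihydro-2H-pyran-2-one | CCC(=C/[C@H](C)C/C=C/C(C)=C/[C@@H](C)C(=O)[C@H](C)[C@@H]1O[C@@](C)(CCO)C[C@H]1C)/C=C/[C@H]1OC(=O)C=C[C@@H]1C | target

## Step count and risks

Total steps: 22. Longest linear sequence: 11 steps (1, 6, 7, 8, 9, 12, 13, 14, 15, 21, 22).

**Step 15 (the proposed new step).** The alanate may add sluggishly to the hindered ketone, or the alkoxide may close to an epoxide before the shift. The fallback uses known chemistry, sets out from 5 and 24 and returns at 28. Methylalumination of 5 (AlMe3, Cp2ZrCl2) and iodinolysis give (2R,4E,6E)-7-iodo-2,6-dimethylhepta-4,6-dien-1-ol F1. After O-deprotonation with MeLi, iodine–lithium exchange (t-BuLi, Et2O, −78 °C) and addition to 24 give, on cold quench, (2R,3RS,4E,6E,9R)-3-[(1R)-1-[(2R,3R,5R)-5-{2-[(tert-butyldimethylsilyl)oxy]ethyl}-3,5-dimethyloxolan-2-yl]ethyl]-3,10-dihydroxy-5,9-dimethyldeca-4,6-dien-2-yl methanesulfonate F2. Et3Al (CH2Cl2, −78 → 0 °C) then effects the established Suzuki–Tsuchihashi 1,2-alkenyl shift to (2R,4R,5E,7E,10R)-2-[(2R,3R,5R)-5-{2-[(tert-butyldimethylsilyl)oxy]ethyl}-3,5-dimethyloxolan-2-yl]-11-hydroxy-4,6,10-trimethylundeca-5,7-dien-3-one F3. Dess–Martin oxidation gives (2R,4E,6E,8R,10R)-10-[(2R,3R,5R)-5-{2-[(tert-butyldimethylsilyl)oxy]ethyl}-3,5-dimethyloxolan-2-yl]-2,6,8-trimethyl-9-oxoundeca-4,6-dienal F4, and the iodo-Wittig olefination of step 5 applied to F4 gives 28.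

**Step 12.** The bicyclic acetal may ionise at the wrong C–O bond, or may not form cleanly in step 9 because the C20 methyl sits endo. The fallback replaces the self-protected bicyclic acetal by a monocyclic, sterically controlled oxocarbenium precursor; it sets out from 14 (isolated in this case) and 19 and returns at 23, which is then isolated and mesylated to 24. Silylation of 14 (TBSCl, imidazole) gives (3R,5R)-1-[(tert-butyldimethylsilyl)oxy]-6,6-dimethoxy-3,5-dimethylhexan-3-ol F5. PPTS in CH2Cl2 closes it to tert-butyl{2-[(2R,4R,5RS)-5-methoxy-2,4-dimethyloxolan-2-yl]ethoxy}dimethylsilane F6. BF3·OEt2-mediated addition of enolate 20 to F6 (attack trans to the C20 methyl) gives (2R,4R)-2-(benzyloxy)-4-[(2R,3R,5R)-5-{2-[(tert-butyldimethylsilyl)oxy]ethyl}-3,5-dimethyloxolan-2-yl]pentan-3-one F7, and hydrogenolysis (H2, Pd/C) gives 23.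

**Step 21.** The hindered α-ethyl vinyl iodide may couple slowly, with isomerisation of the β,γ-unsaturated ketone. The fallback reverses the polarity to a Suzuki–Miyaura coupling; it sets out from 28 and 34 and returns at 35. Miyaura borylation of 28 (B2pin2, PdCl2(dppf), KOPh, toluene, 50 °C) gives (3E,5R,7E,9E,11R,13R)-13-[(2R,3R,5R)-5-{2-[(tert-butyldimethylsilyl)oxy]ethyl}-3,5-dimethyloxolan-2-yl]-5,9,11-trimethyl-3-(4,4,5,5-tetramethyl-1,3,2-dioxaborolan-2-yl)tetradeca-3,7,9-trien-12-one F8. Iododestannylation of 34 (I2, CH2Cl2, 0 °C) gives (5S,6S)-6-[(E)-2-iodoethenyl]-5-methyl-5,6-dihydro-2H-pyran-2-one F9. Coupling of F8 and F9 (PdCl2(dppf), aqueous K3PO4, DMF, rt) gives 35.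

## Further compounds

F1 | step 15 | (2R,4E,6E)-7-iodo-2,6-dimethylhepta-4,6-dien-1-ol | OC[C@H](C)C/C=C/C(C)=C/I
F2 | step 15 | (2R,3RS,4E,6E,9R)-3-[(1R)-1-[(2R,3R,5R)-5-{2-[(tert-butyldimethylsilyl)oxy]ethyl}-3,5-dimethyloxolan-2-yl]ethyl]-3,10-dihydroxy-5,9-dimethyldeca-4,6-dien-2-yl methanesulfonate | OC[C@H](C)C/C=C/C(C)=C/C(O)([C@@H](C)OS(C)(=O)=O)[C@H](C)[C@@H]1O[C@@](C)(CCO[Si](C)(C)C(C)(C)C)C[C@H]1C
F3 | step 15 | (2R,4R,5E,7E,10R)-2-[(2R,3R,5R)-5-{2-[(tert-butyldimethylsilyl)oxy]ethyl}-3,5-dimethyloxolan-2-yl]-11-hydroxy-4,6,10-trimethylundeca-5,7-dien-3-one | OC[C@H](C)C/C=C/C(C)=C/[C@@H](C)C(=O)[C@H](C)[C@@H]1O[C@@](C)(CCO[Si](C)(C)C(C)(C)C)C[C@H]1C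
F4 | step 15 | (2R,4E,6E,8R,10R)-10-[(2R,3R,5R)-5-{2-[(tert-butyldimethylsilyl)oxy]ethyl}-3,5-dimethyloxolan-2-yl]-2,6,8-trimethyl-9-oxoundeca-4,6-dienal | O=C[C@H](C)C/C=C/C(C)=C/[C@@H](C)C(=O)[C@H](C)[C@@H]1O[C@@](C)(CCO[Si](C)(C)C(C)(C)C)C[C@H]1C
F5 | step 12 | (3R,5R)-1-[(tert-butyldimethylsilyl)oxy]-6,6-dimethoxy-3,5-dimethylhexan-3-ol | COC(OC)[C@H](C)C[C@@](C)(O)CCO[Si](C)(C)C(C)(C)C
F6 | step 12 | tert-butyl{2-[(2R,4R,5RS)-5-methoxy-2,4-dimethyloxolan-2-yl]ethoxy}dimethylsilane | COC1O[C@@](C)(CCO[Si](C)(C)C(C)(C)C)C[C@H]1C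
F7 | step 12 | (2R,4R)-2-(benzyloxy)-4-[(2R,3R,5R)-5-{2-[(tert-butyldimethylsilyl)oxy]ethyl}-3,5-dimethyloxolan-2-yl]pentan-3-one | C[C@@H](OCc1ccccc1)C(=O)[C@H](C)[C@@H]1O[C@@](C)(CCO[Si](C)(C)C(C)(C)C)C[C@H]1C
F8 | step 21 | (3E,5R,7E,9E,11R,13R)-13-[(2R,3R,5R)-5-{2-[(tert-butyldimethylsilyl)oxy]ethyl}-3,5-dimethyloxolan-2-yl]-5,9,11-trimethyl-3-(4,4,5,5-tetramethyl-1,3,2-dioxaborolan-2-yl)tetradeca-3,7,9-trien-12-one | CC/C(B1OC(C)(C)C(C)(C)O1)=C/[C@H](C)C/C=C/C(C)=C/[C@@H](C)C(=O)[C@H](C)[C@@H]1O[C@@](C)(CCO[Si](C)(C)C(C)(C)C)C[C@H]1C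
F9 | step 21 | (5S,6S)-6-[(E)-2-iodoethenyl]-5-methyl-5,6-dihydro-2H-pyran-2-one | I/C=C/[C@H]1OC(=O)C=C[C@@H]1C
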